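**Retrosynthetic overview**
- Feature: C5 is a CH2 between the E C6=C7 alkene and C4 of the C3–C4 oxirane. With the oxirane read as an E C3=C4 alkene, C3=C4–C5–C6=C7 is a skipped diene and C5–C6 is an allyl–alkenyl bond. C6–C13, with the C8 tertiary vinyl carbinol and the methyl groups on C8 and C12, has the carbon skeleton of (S)-linalool.
- Late disconnections: the oxirane oxygen goes in last (chiral dioxirane). C5–C6 comes from a C5 allylic carbonate and an E C6 alkenylboronate under palladium and closes the 14-membered ring. The boronate comes from cross-metathesis at the linalool vinyl group.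
- Lactone region: C3=C4 by Wittig reaction. C1–C14 and the lactone C–O bond come from a chelation-controlled indium allylation of a C13-hydroxy C14 aldehyde with a Baylis–Hillman bromide.
- Linalool side: SeO2 oxidises C13, a methoxymethylene Wittig reaction adds C14, iminium transfer hydrogenation sets C12, and proline aminoxylation sets C13.
- Ring order: γ-lactone (step 11), 14-membered carbocycle (step 19), oxirane (step 20).

Key step: step 19

Numbering: cembrane numbering is used throughout. C1 is the lactone ring-fusion CH, C14 the lactone O–CH, C15 the α-carbon, C16 the lactone C=O and C17 the exocyclic =CH2.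
Assumption: (S)-(+)-linalool is bought in high enantiomeric purity. The enol ether of step 2 and the enal of step 3 are E/Z mixtures drawn as E, which has no consequence because both alkenes are consumed.

**Step 1**
Reactants: 1 (S)-linalool
Product: 2 (2E,6S)-6-hydroxy-2,6-dimethylocta-2,7-dienal (CHO = C13)
Conditions: SeO2 (1.1 equiv), 1,4-dioxane, 80 °C
Reagents that add atoms: selenium dioxide, O=[Se]=O
Why: Riley allylic oxidation (ene reaction, then [2,3]-sigmatropic shift) picks the electron-rich trisubstituted alkene and its E-methyl group, which becomes C13, whereas the vinyl group has no allylic hydrogen and the C8 stereocentre from the chiral pool is not touched.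

**Step 2**
Reactants: 2 (2E,6S)-6-hydroxy-2,6-dimethylocta-2,7-dienal
Product: 3 (3S,6E)-9-methoxy-3,7-dimethylnona-1,6,8-trien-3-ol
Conditions: MeOCH2PPh3Cl (2.5 equiv), KOtBu (2.4 equiv), THF, 0 °C to rt
Reagents that add atoms: (methoxymethyl)triphenylphosphonium chloride, COC[P+](c1ccccc1)(c1ccccc1)c1ccccc1.[Cl-]
Why: Wittig methoxymethylenation brings in C14, the one ring carbon between the linalool chain and the lactone that no other building block supplies, and the extra equivalent of ylide only deprotonates the C8 alcohol reversibly.

**Step 3**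
Reactants: 3 (3S,6E)-9-methoxy-3,7-dimethylnona-1,6,8-trien-3-ol
Product: 5 (2E,7S)-7-hydroxy-3,7-dimethylnona-2,8-dienal as an E/Z mixture at C12=C13, via deconjugated aldehyde 4 (not isolated)
Conditions: PPTS (0.2 equiv), THF/H2O (4:1), 40 °C; then DBU (0.1 equiv), CH2Cl2, 0 °C to rt
Reagents that add atoms: water, O
Why: Enol ether hydrolysis gives the β,γ-unsaturated aldehyde and base-mediated conjugation then moves the alkene from C11=C12 to C12=C13, so that C12 becomes the β-carbon of a citral-type enal, while the weak acid leaves the tertiary allylic alcohol intact.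

**Step 4**
Reactants: 5 (2E,7S)-7-hydroxy-3,7-dimethylnona-2,8-dienal
Product: 6 (3S,7S)-7-hydroxy-3,7-dimethylnon-8-enal
Conditions: morpholinium salt of (S)-TRIP (20 mol %), Hantzsch ester (diethyl 1,4-dihydro-2,6-dimethylpyridine-3,5-dicarboxylate, 1.2 equiv), 1,4-dioxane, 50 °C
Reagents that add atoms: none
Why: Organocatalytic transfer hydrogenation by asymmetric counteranion-directed iminium catalysis sends hydride only to C12 of the conjugated iminium ion, so the C6=C7 vinyl group that a metal/H2 hydrogenation would reduce first is untouched, rapid E/Z exchange of the iminium ion makes the reduction stereoconvergent, and the chiral phosphate sets 12S (the S acid is the antipode of the one that takes citral to (R)-citronellal).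

**Step 5**
Reactants: 6 (3S,7S)-7-hydroxy-3,7-dimethylnon-8-enal
Product: 8 (2R,3S,7S)-2-(anilinooxy)-3,7-dimethylnon-8-ene-1,7-diol, via anilinooxy aldehyde 7 (not isolated)
Conditions: PhNO (1.0 equiv, slow addition), L-proline (20 mol %), MeCN, −20 °C; then NaBH4, MeOH, 0 °C
Reagents that add atoms: nitrosobenzene, O=Nc1ccccc1
Why: Proline-catalysed α-aminoxylation, in which the enamine attacks the oxygen of nitrosobenzene held by the carboxylic acid proton, sets 13R under catalyst control with L-proline irrespective of the neighbouring C12 centre, and immediate borohydride reduction avoids handling the oligomerising α-oxy aldehyde.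

**Step 6**
Reactants: 8 (2R,3S,7S)-2-(anilinooxy)-3,7-dimethylnon-8-ene-1,7-diol
Product: 9 (2R,3S,7S)-3,7-dimethylnon-8-ene-1,2,7-triol
Conditions: Zn dust, AcOH/THF, rt
Reagents that add atoms: none
Why: Dissolving-metal reduction cleaves only the weak N–O bond and leaves the alkene, the alcohols and all stereocentres as they are.

**Step 7**
Reactants: 9 (2R,3S,7S)-3,7-dimethylnon-8-ene-1,2,7-triol
Product: 10 (3S,7S,8R)-3,7-dimethyl-8,9-bis(triethylsilyloxy)non-1-en-3-ol
Conditions: TESCl (2.2 equiv), imidazole, CH2Cl2, 0 °C
Reagents that add atoms: chlorotriethylsilane, CC[Si](Cl)(CC)CC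
Why: Silyl ether formation with a chlorosilane and imidazole stops at the primary and secondary alcohols because the tertiary C8 alcohol is too hindered.

**Step 8**
Reactants: 10 (3S,7S,8R)-3,7-dimethyl-8,9-bis(triethylsilyloxy)non-1-en-3-ol
Product: 11 (2R,3S,7S)-7-hydroxy-3,7-dimethyl-2-(triethylsilyloxy)non-8-enal
Conditions: (COCl)2, DMSO, CH2Cl2, −78 to −40 °C; Et3N, −78 °C to 0 °C
Reagents that add atoms: none
Why: Swern oxidation of a bis(triethylsilyl) ether, in which the chlorosulfonium salt attacks the less hindered primary silyl ether oxygen and so oxidises C14 directly to the aldehyde, keeps the C13 silyl ether and, at low temperature, the C13 configuration, and the tertiary alcohol has no carbinol hydrogen to lose.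

**Step 9**
Reactants: 12 3-(tert-butyldimethylsilyloxy)propanal; 13 ethyl acrylate
Product: 14 ethyl 5-(tert-butyldimethylsilyloxy)-3-hydroxy-2-methylidenepentanoate (racemic)
Conditions: DABCO (0.5 equiv), 1,4-dioxane/H2O (1:1), rt
Reagents that add atoms: none
Why: Morita–Baylis–Hillman reaction joins C1 to C15, and the new carbinol centre is racemic and is erased in the next step.

**Step 10**
Reactants: 14 ethyl 5-(tert-butyldimethylsilyloxy)-3-hydroxy-2-methylidenepentanoate
Product: 15 ethyl (2Z)-2-(bromomethyl)-5-(tert-butyldimethylsilyloxy)pent-2-enoate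
Conditions: NBS, Me2S, CH2Cl2, 0 °C to rt
Reagents that add atoms: N-bromosuccinimide, O=C1CCC(=O)N1Br
Why: Corey–Kim-type activation of the alcohol and SN2′ attack of bromide give the rearranged primary allylic bromide as the Z isomer (C2 chain cis to CH2Br and trans to the ester), and the neutral conditions keep the silyl ether.

**Step 11**
Reactants: 11 (2R,3S,7S)-7-hydroxy-3,7-dimethyl-2-(triethylsilyloxy)non-8-enal; 15 ethyl (2Z)-2-(bromomethyl)-5-(tert-butyldimethylsilyloxy)pent-2-enoate
Product: 19 (4S,5R)-4-[2-(tert-butyldimethylsilyloxy)ethyl]-5-[(1R,2S,6S)-1,6-dihydroxy-2,6-dimethyloct-7-en-1-yl]-3-methylideneoxolan-2-one, via free hydroxy aldehyde 16 (not isolated), via allylindium reagent 17 (not isolated), via open trihydroxy ester 18 (not isolated)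
Conditions: AcOH/THF/H2O (3:1:1), rt; dilute with THF/H2O, 15 (1.3 equiv), In powder (1.5 equiv), rt; crude adduct, PPTS (10 mol %), toluene, 50 °C
Reagents that add atoms: none
Why: Barbier-type indium allylation in water followed by acid-catalysed lactonisation: the Z-crotyl-type allylindium reagent reacts at its γ-carbon C1 through a closed Zimmerman–Traxler chair to give the 14,1-syn adduct and hence the cis-fused lactone (1S), trivalent indium chelated between the aldehyde oxygen and the free C13 hydroxyl directs attack anti to the C12 chain to give the 13,14-syn diol (14R), and the five-membered lactone on O14 forms in preference to the six-membered one on O13.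

**Step 12**
Reactants: 19 lactone diol
Product: 20 13-acetate of 19 (1S,8S,12S,13R,14R; C8–OH free; C3–OTBS)
Conditions: Ac2O (1.5 equiv), pyridine, DMAP (5 mol %), CH2Cl2, 0 °C
Reagents that add atoms: acetic anhydride, CC(=O)OC(C)=O
Why: Nucleophilic catalysis acylates the only secondary alcohol, the tertiary allylic C8 alcohol being far slower.

**Step 13**
Reactants: 20 13-acetate silyl ether
Product: 21 primary C3 alcohol (lactone C1 carries CH2CH2OH)
Conditions: HF·pyridine, pyridine, THF, 0 °C to rt
Reagents that add atoms: none
Why: Fluoride-driven desilylation under buffered acidic conditions frees the primary C3 alcohol without acetate migration or conjugate addition to the methylene lactone.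

**Step 14**
Reactants: 21 primary C3 alcohol
Product: 22 C3 aldehyde (lactone C1 carries CH2CHO)
Conditions: Dess–Martin periodinane, CH2Cl2, 0 °C to rt
Reagents that add atoms: none
Why: Dess–Martin oxidation is neutral and fast, takes the primary alcohol to the aldehyde and cannot oxidise or transpose the tertiary allylic alcohol.

**Step 15**
Reactants: 22 C3 aldehyde
Product: 23 (3E)-enal (lactone C1 carries CH2–CH=C(CH3)–CHO; CHO = C5)
Conditions: Ph3P=C(CH3)CHO (1.5 equiv), toluene, 80 °C
Reagents that add atoms: 2-(triphenylphosphoranylidene)propanal, CC(C=O)=P(c1ccccc1)(c1ccccc1)c1ccccc1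
Why: The Wittig reaction of a stabilised formyl ylide gives the E trisubstituted C3=C4 enal, and the weakly nucleophilic ylide reacts with the aliphatic aldehyde in preference to the lactone, the acetate or the product enal.

**Step 16**
Reactants: 23 (3E)-enal
Product: 24 (3E)-allylic alcohol (C5–OH)
Conditions: NaBH4, CeCl3·7H2O, MeOH, −78 °C
Reagents that add atoms: none
Why: Luche reduction gives clean 1,2-reduction of the enal at low temperature, much faster than any hydride addition to the methylene lactone.

**Step 17**
Reactants: 24 (3E)-allylic alcohol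
Product: 25 (3E)-allylic methyl carbonate (C5–OCO2Me; C7 vinyl; C8–OH free)
Conditions: ClCO2Me, pyridine, CH2Cl2, 0 °C
Reagents that add atoms: methyl chloroformate, COC(=O)Cl
Why: Acylation of the unhindered primary allylic alcohol with a chloroformate installs a leaving group that will release its own base, and the tertiary alcohol stays free.

**Step 18**
Reactants: 25 (3E)-allylic methyl carbonate; 26 vinylboronic acid pinacol ester
Product: 27 seco allylic carbonate (6E)-alkenylboronate (1S,8S,12S,13R,14R)
Conditions: 26 (4 equiv), second-generation Hoveyda–Grubbs catalyst (10 mol %), CH2Cl2, 40 °C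
Reagents that add atoms: none
Why: Olefin cross-metathesis engages only the monosubstituted C7 vinyl group, whose free allylic hydroxyl favours the reaction, because the trisubstituted C3=C4 and the electron-poor 1,1-disubstituted C15=C17 alkenes are poor partners, the bulky boronate and the quaternary C8 enforce E geometry, and the terminal CH2 of linalool is exchanged for the CH–B carbon that becomes C6.

**Step 19**
Reactants: 27 seco allylic carbonate (6E)-alkenylboronate
Product: 28 3,4-deoxy macrocycle (3E,6E; 1S,8S,12S,13R,14R)
Conditions: Pd(PPh3)4 (10 mol %), THF, 50 °C, 27 added by syringe pump over 12 h to a final 1 mM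
Reagents that add atoms: none
Why: Zerovalent palladium ionises the primary allylic methyl carbonate with loss of CO2 to a syn-configured η3-allyl(methoxo)palladium complex over C3–C4–C5, and the palladium-bound methoxide, not an external base, activates the pinacol boronate so that the E-alkenyl group passes from boron to palladium with retention. Reductive elimination then joins C6 to the unsubstituted C5 terminus; the closest known reactions are the Suzuki–Miyaura-type coupling of allylic carbonates with alkenylboron reagents under neutral conditions and the Stille allyl–alkenyl macrocyclisation. The 14-membered carbocycle closes end to end within a macrocyclic (allyl)(alkenyl)palladium species, whereas bonding at C3 would give a 12-membered ring with an isopropenyl branch and is disfavoured because C3 is secondary and next to the lactone. No stereocentre is formed, and the five existing ones (C1, C8, C12, C13, C14) lie away from the reacting carbons. The step needs C5-over-C3 regioselectivity, retention of both E geometries and ring closure over oligomerisation: the first rests on the steric difference of the allyl termini, the second on stereoretentive transmetalation and capture of the syn-allyl complex before π–σ–π isomerisation, the third on slow addition. Because the methoxide is handed directly to boron and leaves as MeOBpin, the acetate, the methylene lactone and the free tertiary alcohol see no free base.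

**Step 20**
Reactants: 28 3,4-deoxy macrocycle
Product: 29 target CNP0202356.4 (1S,3R,4R,8S,12S,13R,14R)
Conditions: D-fructose-derived Shi ketone (0.3 equiv), KHSO5 (as Oxone, 1.3 equiv), K2CO3, Na2B4O7 buffer, Bu4NHSO4 (cat.), MeCN/CH2(OMe)2/H2O, 0 °C
Reagents that add atoms: potassium peroxymonosulfate KHSO5, [K+].[O-]S(=O)(=O)OO
Why: Shi epoxidation: the dioxirane from the D-fructose-derived ketone attacks E trisubstituted alkenes through a spiro transition state to give the R,R-oxirane, here 3R,4R, and it prefers the most electron-rich alkene C3=C4 over C6=C7, which is disubstituted, inductively deactivated by the C8 hydroxyl and shielded by the quaternary C8, and over the electron-poor methylene lactone.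

**Compound list**
1 | (S)-linalool, (3S)-3,7-dimethylocta-1,6-dien-3-ol | CC(C)=CCC[C@](C)(O)C=C | starting material
2 | (2E,6S)-6-hydroxy-2,6-dimethylocta-2,7-dienal | O=C/C(C)=C/CC[C@](C)(O)C=C | intermediate
3 | (3S,6E)-9-methoxy-3,7-dimethylnona-1,6,8-trien-3-ol (enol ether E/Z, drawn E) | CO/C=C/C(C)=C/CC[C@](C)(O)C=C | intermediate
4 | (3E,7S)-7-hydroxy-3,7-dimethylnona-3,8-dienal (not isolated) | O=CC/C(C)=C/CC[C@](C)(O)C=C | intermediate
5 | (2E,7S)-7-hydroxy-3,7-dimethylnona-2,8-dienal (E/Z, drawn E) | O=C/C=C(\C)CCC[C@](C)(O)C=C | intermediate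
6 | (3S,7S)-7-hydroxy-3,7-dimethylnon-8-enal | O=CC[C@@H](C)CCC[C@](C)(O)C=C | intermediate
7 | (2R,3S,7S)-2-(anilinooxy)-7-hydroxy-3,7-dimethylnon-8-enal (not isolated) | O=C[C@H](ONc1ccccc1)[C@@H](C)CCC[C@](C)(O)C=C | intermediate
8 | (2R,3S,7S)-2-(anilinooxy)-3,7-dimethylnon-8-ene-1,7-diol | OC[C@H](ONc1ccccc1)[C@@H](C)CCC[C@](C)(O)C=C | intermediate
9 | (2R,3S,7S)-3,7-dimethylnon-8-ene-1,2,7-triol | OC[C@H](O)[C@@H](C)CCC[C@](C)(O)C=C | intermediate
10 | (3S,7S,8R)-3,7-dimethyl-8,9-bis(triethylsilyloxy)non-1-en-3-ol | CC[Si](CC)(CC)OC[C@H](O[Si](CC)(CC)CC)[C@@H](C)CCC[C@](C)(O)C=C | intermediate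
11 | (2R,3S,7S)-7-hydroxy-3,7-dimethyl-2-(triethylsilyloxy)non-8-enal | O=C[C@H](O[Si](CC)(CC)CC)[C@@H](C)CCC[C@](C)(O)C=C | intermediate
12 | 3-(tert-butyldimethylsilyloxy)propanal | O=CCCO[Si](C)(C)C(C)(C)C | starting material
13 | ethyl acrylate | C=CC(=O)OCC | starting material
14 | ethyl 5-(tert-butyldimethylsilyloxy)-3-hydroxy-2-methylidenepentanoate (racemic) | C=C(C(=O)OCC)C(O)CCO[Si](C)(C)C(C)(C)C | intermediate
15 | ethyl (2Z)-2-(bromomethyl)-5-(tert-butyldimethylsilyloxy)pent-2-enoate | CCOC(=O)/C(CBr)=C/CCO[Si](C)(C)C(C)(C)C | intermediate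
16 | (2R,3S,7S)-2,7-dihydroxy-3,7-dimethylnon-8-enal (not isolated) | O=C[C@H](O)[C@@H](C)CCC[C@](C)(O)C=C | intermediate
17 | allylindium reagent from 15, drawn as the dibromide (not isolated) | CCOC(=O)/C(C[In](Br)Br)=C/CCO[Si](C)(C)C(C)(C)C | intermediate
18 | ethyl (3S,4R,5R,6S,10S)-3-[2-(tert-butyldimethylsilyloxy)ethyl]-4,5,10-trihydroxy-6,10-dimethyl-2-methylidenedodec-11-enoate (not isolated) | C=C(C(=O)OCC)[C@H](CCO[Si](C)(C)C(C)(C)C)[C@@H](O)[C@H](O)[C@@H](C)CCC[C@](C)(O)C=C | intermediate
19 | (4S,5R)-4-[2-(tert-butyldimethylsilyloxy)ethyl]-5-[(1R,2S,6S)-1,6-dihydroxy-2,6-dimethyloct-7-en-1-yl]-3-methylideneoxolan-2-one | C=C1C(=O)O[C@@H]([C@H](O)[C@@H](C)CCC[C@](C)(O)C=C)[C@H]1CCO[Si](C)(C)C(C)(C)C | intermediate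
20 | 13-acetate of 19 | C=C1C(=O)O[C@@H]([C@H](OC(C)=O)[C@@H](C)CCC[C@](C)(O)C=C)[C@H]1CCO[Si](C)(C)C(C)(C)C | intermediate
21 | primary C3 alcohol | C=C1C(=O)O[C@@H]([C@H](OC(C)=O)[C@@H](C)CCC[C@](C)(O)C=C)[C@H]1CCO | intermediate
22 | C3 aldehyde | C=C1C(=O)O[C@@H]([C@H](OC(C)=O)[C@@H](C)CCC[C@](C)(O)C=C)[C@H]1CC=O | intermediate
23 | (3E)-enal, C5 aldehyde | C=C1C(=O)O[C@@H]([C@H](OC(C)=O)[C@@H](C)CCC[C@](C)(O)C=C)[C@H]1C/C=C(\C)C=O | intermediate
24 | (3E)-allylic alcohol, C5–OH | C=C1C(=O)O[C@@H]([C@H](OC(C)=O)[C@@H](C)CCC[C@](C)(O)C=C)[C@H]1C/C=C(\C)CO | intermediate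
25 | (3E)-allylic methyl carbonate | C=C1C(=O)O[C@@H]([C@H](OC(C)=O)[C@@H](C)CCC[C@](C)(O)C=C)[C@H]1C/C=C(\C)COC(=O)OC | intermediate
26 | vinylboronic acid pinacol ester | C=CB1OC(C)(C)C(C)(C)O1 | starting material
27 | seco allylic carbonate (6E)-alkenylboronate | C=C1C(=O)O[C@@H]([C@H](OC(C)=O)[C@@H](C)CCC[C@](C)(O)/C=C/B2OC(C)(C)C(C)(C)O2)[C@H]1C/C=C(\C)COC(=O)OC | intermediate
28 | 3,4-deoxy macrocycle (3E,6E) | C=C1C(=O)O[C@H]2[C@H](OC(C)=O)[C@@H](C)CCC[C@](C)(O)/C=C/C/C(C)=C/C[C@@H]12 | intermediate
29 | CNP0202356.4 | C=C1C(=O)O[C@H]2[C@H](OC(C)=O)[C@@H](C)CCC[C@](C)(O)/C=C/C[C@@]3(C)O[C@@H]3C[C@@H]12 | target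

**Step count**
Total step count: 20. Longest linear sequence: 18 steps from 1 (steps 1–8 and 11–20). Steps 9 and 10 form the two-step side branch.

**Steps most likely to fail**

Step 19.
- What may go wrong: transmetalation of the pinacol boronate may be slow. The allylpalladium complex then has time to lose a β-hydrogen, the boronate to protodeboronate, or two molecules to couple, so that oligomerisation outruns ring closure.
- Fallback: it sets out from carbonate 25 and comes back at macrocycle 28. The same C5–C6 bond is made first and between two molecules. Compounds 25 and 26 with Pd(PPh3)4 in THF should give the C5-vinyl seco triene F1, in which C3=C4–C5–C6=CH2 is already the skipped diene.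
- Ring-closing metathesis of the two terminal alkenes of F1 (second-generation Grubbs catalyst, dilute CH2Cl2, 40 °C) then closes the 14-membered ring at C6=C7. The E alkene is expected as the less strained isomer.
- This path also makes step 18 unnecessary, so it covers a sluggish cross-metathesis as well.

Step 20.
- What may go wrong: the ring conformation may expose only one face of C3=C4 and override the catalyst, giving poor or reversed facial selectivity. Prolonged exposure to the basic buffer may also start oxidation at C6=C7 or hydrolysis of the acetate and lactone.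
- Fallback: it sets out from 28 and comes back at 29, and it uses the substrate bias instead of fighting it. NBS in THF/H2O at 0 °C delivers bromine to the exposed face of the most nucleophilic alkene, and water opens the bromonium ion at the tertiary C4 from the hidden face. This gives the (3S,4R)-bromohydrin F2.
- DBU in CH2Cl2 then closes the oxirane with inversion at C3, so the oxygen ends on the face that a direct oxidant cannot reach.

Step 11.
- What may go wrong: the free α-hydroxy aldehyde may dimerise, epimerise at C13 through its enediol, or be captured before chelation is complete. Material is then lost and the facial selectivity at C14 drops.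
- Fallback: it sets out from aldehyde 6 and comes back at the open trihydroxy ester 18. The α-oxy aldehyde 7 is generated with L-proline and PhNO as in step 5 but is not reduced. The mixture is diluted with THF/H2O and treated at once with 15 and In powder (tandem aminoxylation–allylation), which should give the 13-anilinooxy adduct F3.
- Zn in AcOH then cleaves the N–O bond to give 18, which lactonises to 19 as before.
- The aldehyde is consumed as it forms, the O–N donor can still chelate indium, and four steps are saved. The facial selectivity of this variant is less well secured, which is why it is not the first choice.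

**Further compounds**
F1 | step 19 | C5-vinyl seco triene (lactone C1 carries CH2–CH=C(CH3)–CH2–CH=CH2; 3E; 1S,8S,12S,13R,14R) | C=C1C(=O)O[C@@H]([C@H](OC(C)=O)[C@@H](C)CCC[C@](C)(O)C=C)[C@H]1C/C=C(\C)CC=C
F2 | step 20 | (3S,4R)-3-bromo-4-hydroxy macrocycle (bromohydrin of 28) | C=C1C(=O)O[C@H]2[C@H](OC(C)=O)[C@@H](C)CCC[C@](C)(O)/C=C/C[C@@](C)(O)[C@@H](Br)C[C@@H]12
F3 | step 11 | ethyl (3S,4R,5R,6S,10S)-5-(anilinooxy)-3-[2-(tert-butyldimethylsilyloxy)ethyl]-4,10-dihydroxy-6,10-dimethyl-2-methylidenedodec-11-enoate | C=C(C(=O)OCC)[C@H](CCO[Si](C)(C)C(C)(C)C)[C@@H](O)[C@H](ONc1ccccc1)[C@@H](C)CCC[C@](C)(O)C=C
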